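The γ-lactone is disconnected between its carbonyl carbon C12 and the ring-fusion carbon C13. C13 is α to the C14 ketone of the cyclohexanedione ring, and C12 hangs on the spiro-carbinol oxygen O11. In the key step, [(Ph3P)CuH]6 delivers hydride to C18 of a cyclohexenone (C14=O, C13=C18) whose C18 bears the C10 methyl carbonate. The regiodefined C13 enolate then closes the lactone by 5-exo C-acylation, which fixes the C18 hydrogen trans to the C16 side chain and the cis ring fusion. The precursor comes from a spiro Diels–Alder adduct, a photoredox aldehyde alkylation and a Robinson-type aldol closure. C13 methylation, ring-closing metathesis and oxidation finish the synthesis.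

Key step: step 21

Remark on numbering: target locants are used throughout: C1(Me)–C2–C3–C4–C5–C6=C7(CO2H)–C8(Me)–C9–C10(spiro)–O11–C12(=O)–C13(Me)–C14(=O)–C15(=O)–C16–C17–C18, with C16–C19(Me)–C20–C1 closing the 11-membered ring, C10–C18 and C13–C18 bonded.

Remark on the chemistry: the target is taken as the diketo tautomer drawn, and C16 (α to C15=O) is assumed to hold its configuration in the bridged macrocycle. The C15 carbinol centre of compounds 23–34 is an epimer mixture of no consequence (left undefined in the SMILES) and is oxidised in the last step.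

**Fragment 1 (C15, C16, C19, C20, C1, C2)**

Step 1
Reactants: 1 cis-3,5-dimethylcyclohexanone
Product: 2 (3S,5R)-3,5-dimethyl-1-(trimethylsilyloxy)cyclohex-1-ene
Conditions: lithium (S,S)-bis(1-phenylethyl)amide (from the amine and nBuLi), Me3SiCl (internal quench), THF, −100 °C
Reagents that add atoms: chlorotrimethylsilane C[Si](C)(C)Cl
Why: Enantioselective deprotonation of a meso ketone by a chiral lithium amide separates the enantiotopic axial α-hydrogens and so differentiates the two methyl-bearing centres (later C19 and C1); the (S,S) base is chosen by analogy with the sense known for 4-substituted cyclohexanones, and its antipode would serve if correlation showed the opposite.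

Step 2
Reactants: 2 (3S,5R)-3,5-dimethyl-1-(trimethylsilyloxy)cyclohex-1-ene
Product: 3 (3R,5S)-3,5-dimethyl-6-oxohexanoic acid
Conditions: O3, CH2Cl2/MeOH, −78 °C; then Me2S
Reagents that add atoms: ozone [O-][O+]=O
Why: Ozonolysis of a silyl enol ether cleaves the C=C bond to an aldehyde and, after loss of silicon, a carboxylic acid without touching either stereocentre.

Step 3
Reactants: 3 (3R,5S)-3,5-dimethyl-6-oxohexanoic acid
Product: 4 (3R,5S)-3,5-dimethylhept-6-enoic acid
Conditions: Ph3PCH3Br, KOtBu (2.2 equiv), THF, 0 °C
Reagents that add atoms: methylenetriphenylphosphorane C=P(c1ccccc1)(c1ccccc1)c1ccccc1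
Why: Wittig methylenation of the aldehyde in the presence of the carboxylate installs the C2 vinyl group; the salt-free, cold conditions should spare the α-stereocentre (C1).

Step 4
Reactants: 4 (3R,5S)-3,5-dimethylhept-6-enoic acid
Product: 5 (3R,5S)-3,5-dimethylhept-6-en-1-ol
Conditions: LiAlH4, Et2O, 0 °C to rt
Reagents that add atoms: none
Why: Hydride reduction of the carboxylic acid gives the primary alcohol and leaves the isolated alkene alone.

Step 5
Reactants: 5 (3R,5S)-3,5-dimethylhept-6-en-1-ol
Product: 6 (3R,5S)-3,5-dimethylhept-6-enal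
Conditions: Dess–Martin periodinane, NaHCO3, CH2Cl2, 0 °C to rt
Reagents that add atoms: none
Why: Periodinane oxidation stops at the aldehyde, which has no α-stereocentre to lose (C16 is still CH2).

**Fragment 2 (dienophile)**

Step 6
Reactants: 7 (S)-lactic acid; 8 pivalaldehyde
Product: 9 (2S,5S)-2-tert-butyl-5-methyl-1,3-dioxolan-4-one
Conditions: TsOH (cat.), pentane, reflux with water separator; crystallisation of the cis isomer
Reagents that add atoms: none
Why: Acid-catalysed acetalisation of the α-hydroxy acid gives mainly the cis dioxolanone, so the lactate centre fixes the acetal centre that later acts as the controller.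

Step 7
Reactants: 9 (2S,5S)-2-tert-butyl-5-methyl-1,3-dioxolan-4-one
Product: 10 (2R)-5-bromo-2-tert-butyl-5-methyl-1,3-dioxolan-4-one (C5 epimers)
Conditions: NBS, AIBN (cat.), cyclohexane, reflux
Reagents that add atoms: N-bromosuccinimide O=C1CCC(=O)N1Br
Why: Radical bromination takes place at the captodatively stabilised C5 position; the C5 configuration is lost in the next step.

Step 8
Reactants: 10 (2R)-5-bromo-2-tert-butyl-5-methyl-1,3-dioxolan-4-one
Product: 11 (S)-2-tert-butyl-5-methylene-1,3-dioxolan-4-one
Conditions: DBU, benzene, rt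
Reagents that add atoms: none
Why: E2 elimination of HBr from the tertiary bromide gives the exo-methylene lactone, a chiral α-hydroxyacrylate equivalent.

**Fragment 3 (diene)**

Step 9
Reactants: 12 but-2-yn-1-ol
Product: 13 (E)-2-(tributylstannyl)but-2-en-1-ol
Conditions: Bu3SnH, PdCl2(PPh3)2 (cat.), THF, rt
Reagents that add atoms: tributyltin hydride CCCC[SnH](CCCC)CCCC
Why: Palladium-catalysed syn hydrostannation, directed to the carbon next to the hydroxymethyl group, puts tin on the future C7 and fixes the C7=C8 geometry.

Step 10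
Reactants: 13 (E)-2-(tributylstannyl)but-2-en-1-ol
Product: 14 tert-butyldimethylsilyl ether of 13
Conditions: tBuMe2SiCl, imidazole, DMF, rt
Reagents that add atoms: tert-butyldimethylsilyl chloride CC(C)(C)[Si](C)(C)Cl
Why: Standard silylation masks the primary alcohol that becomes the C7 carboxyl at the end.

Step 11
Reactants: 15 pent-1-en-4-yne
Product: 16 (E)-1-iodopenta-1,4-diene
Conditions: Cp2Zr(H)Cl, THF, rt; then I2, 0 °C
Reagents that add atoms: iodine II
Why: Hydrozirconation is faster at the terminal alkyne than at the alkene and is syn, so iodinolysis gives the (E)-vinyl iodide with retention.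

Step 12
Reactants: 14 silyl ether of the stannane; 16 (E)-1-iodopenta-1,4-diene
Product: 17 tert-butyl{[(2Z,3E)-2-ethylidenehepta-3,6-dien-1-yl]oxy}dimethylsilane
Conditions: Pd(PPh3)4 (cat.), CuI (cat.), CsF, DMF, 45 °C
Reagents that add atoms: none
Why: Stille coupling proceeds with retention at both sp2 carbons and gives the diene with methyl (C8) and the allyl-bearing terminus (C5) both "outside".

**Assembly**

Step 13
Reactants: 11 (S)-2-tert-butyl-5-methylene-1,3-dioxolan-4-one; 17 triene
Product: 18 spiro Diels–Alder adduct (cyclohexene with C5 allyl, C7 CH2OTBS and C8 methyl, spiro at C10 to the 2-tert-butyl-1,3-dioxolan-4-one)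
Conditions: toluene, BHT (trace), 110 °C, sealed tube
Reagents that add atoms: none
Why: Thermal Diels–Alder reaction in which the methylene carbon (C9) bonds to the more nucleophilic diene terminus C8; the lactone carbonyl sits exo so O11 ends cis to the C5 and C8 substituents, and the diene adds anti to the tert-butyl group, which should give C5, C8 and C10 as in the target.

Step 14
Reactants: 18 spiro Diels–Alder adduct
Product: 19 α-hydroxy methyl ketone (C10–OH, C18 acetyl)
Conditions: MeLi (1.1 equiv), THF, −78 °C; aq. NH4Cl
Reagents that add atoms: methyllithium [Li]C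
Why: Acyl substitution at the lactone carbonyl: the cyclic tetrahedral alkoxide is stable in the cold and collapses on work-up to the methyl ketone with loss of pivalaldehyde, freeing the tertiary hydroxyl O11.

Step 15
Reactants: 19 α-hydroxy methyl ketone
Product: 21 bromomethyl ketone O11-trimethylsilyl ether, via bis-silyl enol ether 20 (not isolated)
Conditions: Me3SiOTf, Et3N, CH2Cl2, 0 °C; then NBS, THF, −78 to 0 °C
Reagents that add atoms: trimethylsilyl triflate C[Si](C)(C)OS(=O)(=O)C(F)(F)F; N-bromosuccinimide O=C1CCC(=O)N1Br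
Why: Soft enolisation can give only the C18=C17 silyl enol ether (C10 is quaternary) and also caps O11; electrophilic bromination of the enol ether is faster than attack on the isolated alkenes.

Step 16
Reactants: 21 bromomethyl ketone; 6 (3R,5S)-3,5-dimethylhept-6-enal
Product: 22 γ-keto aldehyde (new C16–C17 bond, C16 stereocentre)
Conditions: Ru(bpy)3Cl2 (cat.), (2S,5R)-2-tert-butyl-3,5-dimethylimidazolidin-4-one triflate salt (20 mol%), 2,6-lutidine, DMF, visible light, rt
Reagents that add atoms: none
Why: Photoredox organocatalytic α-alkylation of an aldehyde: the α-keto radical from 21 adds to the open face of the chiral enamine of 6, so C16 is set by the catalyst; the antipode named is chosen by analogy (the CIP sense is inverted relative to simple alkanals because the branched chain outranks the ketomethyl group).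

Step 17
Reactants: 22 γ-keto aldehyde
Product: 24 dihydroxy diketone (C15–OH, C14 acetyl, C10–OH), via lithium alkoxide of the enol ether adduct 23 (not isolated)
Conditions: (1-ethoxyvinyl)lithium (ethyl vinyl ether, tBuLi), THF, −78 °C; then 1 M HCl, THF, 0 °C
Reagents that add atoms: (1-ethoxyvinyl)lithium [Li]C(=C)OCC; water O
Why: The acetyl anion equivalent adds to the aldehyde faster than to the hindered C18 ketone; acid hydrolysis unmasks the methyl ketone and removes the O11 silyl group, so both oxygens of the future dione (C14, C15) are in place.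

Step 18
Reactants: 24 dihydroxy diketone
Product: 25 C15 tert-butyldimethylsilyl ether
Conditions: tBuMe2SiOTf (1.1 equiv), 2,6-lutidine, CH2Cl2, −78 °C
Reagents that add atoms: tert-butyldimethylsilyl triflate CC(C)(C)[Si](C)(C)OS(=O)(=O)C(F)(F)F
Why: The secondary hydroxyl is silylated much faster than the tertiary α-ketol hydroxyl; keeping C15 at the alcohol level protects C16 from epimerisation until the end.

Step 19
Reactants: 25 C15 silyl ether diketone
Product: 26 hydroxy enone (C14=O, C13=C18, C18 bearing the C10 carbinol)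
Conditions: pyrrolidine, AcOH, toluene, 60 °C
Reagents that add atoms: none
Why: Robinson-type intramolecular aldol condensation: the enamine of the methyl ketone (C13) can reach only the C18 carbonyl through a six-membered ring, and dehydration gives the conjugated enone.

Step 20
Reactants: 26 hydroxy enone
Product: 27 enone methyl carbonate (O11–C12)
Conditions: LiN(SiMe3)2 (1.05 equiv), THF, −78 °C; then ClCO2Me
Reagents that add atoms: methyl chloroformate COC(=O)Cl
Why: Fast O–H deprotonation at low temperature and acylation of the tertiary alkoxide install C12 on O11, four atoms away from C13.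

Step 21
Reactants: 27 enone methyl carbonate
Product: 29 β-keto-γ-lactone (C12–C13 bond, C13–H), via copper enolate 28 (not isolated)
Conditions: [(Ph3P)CuH]6 (0.4 equiv of hexamer), toluene, rt to 40 °C; aq. NH4Cl
Reagents that add atoms: none
Why: Proposed new method: hydride transfer from the copper hydride cluster to C18 of the β,β-disubstituted enone gives the regiodefined copper enolate 28, whose C13 attacks the carbonate carbonyl C12 held on O11; loss of methoxide gives the β-keto-γ-lactone, which is then held as its stabilised enolate. The closest known reaction types are the reductive aldol cyclisation of enones with this reagent and the Dieckmann condensation; conjugate reduction followed by intramolecular acylation by a carbonate has not been shown on this substrate class. The lactone closes in the 5-exo-trig mode at the carbonate carbonyl. C18 is set by axial hydride delivery anti to the equatorial C16 side chain (substrate control), so C10 ends cis to C19, and the tether allows only the cis fusion at C13/C18 (C13 is fixed for good in step 22). The step needs 1,4- over 1,2-reduction and C- over O-acylation: the soft copper hydride secures the first, and the five-membered transition state secures the second because O-acylation would need a seven-membered ring.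

Step 22
Reactants: 29 β-keto-γ-lactone
Product: 30 C13-methylated β-keto-γ-lactone
Conditions: K2CO3, MeI, acetone, rt
Reagents that add atoms: iodomethane CI
Why: C-alkylation of the β-keto lactone enolate from the face of the C18 hydrogen (opposite the six-membered ring) gives the cis-fused quaternary centre with the target configuration at C13.

Step 23
Reactants: 30 C13-methylated β-keto-γ-lactone
Product: 31 macrocyclic alkene (C2=C3, 11-membered ring)
Conditions: second-generation Grubbs catalyst (10 mol%), CH2Cl2 (1 mM), 40 °C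
Reagents that add atoms: none
Why: Ring-closing metathesis between the C5 allyl and the C1 vinyl groups, held close by the rigid spiro-bicyclic core, closes the 11-membered carbocycle; the alkene geometry is of no consequence.

Step 24
Reactants: 31 macrocyclic alkene
Product: 32 saturated macrocycle
Conditions: H2 (1 atm), RhCl(PPh3)3 (cat.), benzene, rt
Reagents that add atoms: none
Why: Homogeneous hydrogenation reduces the disubstituted C2=C3 alkene and leaves the trisubstituted C6=C7 alkene and the ketone alone.

Step 25
Reactants: 32 saturated macrocycle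
Product: 33 diol (C7–CH2OH, C15–OH)
Conditions: HF·pyridine, pyridine, THF, 0 °C to rt
Reagents that add atoms: none
Why: Buffered fluoride removes both silyl ethers without base, which the β-keto lactone would not tolerate.

Step 26
Reactants: 33 diol
Product: 34 hydroxy acid (C7–CO2H, C15–OH)
Conditions: TEMPO (cat.), NaOCl (cat.), NaClO2, MeCN/phosphate buffer (pH 6.7), 35 °C
Reagents that add atoms: sodium chlorite [Na+].[O-]Cl=O
Why: Oxoammonium/chlorite oxidation takes the primary allylic alcohol to the acid much faster than it oxidises the hindered secondary α-hydroxy ketone.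

Step 27
Reactants: 34 hydroxy acid
Product: 35 target (CNP0115928.1)
Conditions: Dess–Martin periodinane, CH2Cl2, rt
Reagents that add atoms: none
Why: Periodinane oxidation of the α-hydroxy ketone gives the 1,2-diketone under neutral, non-nucleophilic conditions as the last step, so C16 becomes enolisable only inside the finished macrocycle.

**Compound list**

1 | cis-3,5-dimethylcyclohexanone | O=C1C[C@H](C)C[C@H](C)C1 | starting material
2 | (3S,5R)-3,5-dimethyl-1-(trimethylsilyloxy)cyclohex-1-ene | C[Si](C)(C)OC1=C[C@@H](C)C[C@@H](C)C1 | intermediate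
3 | (3R,5S)-3,5-dimethyl-6-oxohexanoic acid | OC(=O)C[C@H](C)C[C@H](C)C=O | intermediate
4 | (3R,5S)-3,5-dimethylhept-6-enoic acid | OC(=O)C[C@H](C)C[C@H](C)C=C | intermediate
5 | (3R,5S)-3,5-dimethylhept-6-en-1-ol | OCC[C@H](C)C[C@H](C)C=C | intermediate
6 | (3R,5S)-3,5-dimethylhept-6-enal | O=CC[C@H](C)C[C@H](C)C=C | intermediate
7 | (S)-lactic acid | C[C@H](O)C(=O)O | starting material
8 | pivalaldehyde | CC(C)(C)C=O | starting material
9 | (2S,5S)-2-tert-butyl-5-methyl-1,3-dioxolan-4-one | C[C@@H]1O[C@H](C(C)(C)C)OC1=O | intermediate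
10 | (2R)-5-bromo-2-tert-butyl-5-methyl-1,3-dioxolan-4-one (C5 epimers) | CC1(Br)O[C@H](C(C)(C)C)OC1=O | intermediate
11 | (S)-2-tert-butyl-5-methylene-1,3-dioxolan-4-one | C=C1O[C@H](C(C)(C)C)OC1=O | intermediate
12 | but-2-yn-1-ol | CC#CCO | starting material
13 | (E)-2-(tributylstannyl)but-2-en-1-ol | C/C=C(CO)/[Sn](CCCC)(CCCC)CCCC | intermediate
14 | tert-butyldimethylsilyl ether of 13 | C/C=C(CO[Si](C)(C)C(C)(C)C)/[Sn](CCCC)(CCCC)CCCC | intermediate
15 | pent-1-en-4-yne | C=CCC#C | starting material
16 | (E)-1-iodopenta-1,4-diene | I/C=C/CC=C | intermediate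
17 | tert-butyl{[(2Z,3E)-2-ethylidenehepta-3,6-dien-1-yl]oxy}dimethylsilane | C/C=C(CO[Si](C)(C)C(C)(C)C)/C=C/CC=C | intermediate
18 | spiro Diels–Alder adduct (C5 allyl, C7 CH2OTBS, C8 methyl; C10 spiro to the (S)-2-tert-butyl-1,3-dioxolan-4-one) | C=CC[C@H]1C=C(CO[Si](C)(C)C(C)(C)C)[C@@H](C)C[C@@]12O[C@H](C(C)(C)C)OC2=O | intermediate
19 | α-hydroxy methyl ketone (C10–OH, C18 acetyl) | C=CC[C@H]1C=C(CO[Si](C)(C)C(C)(C)C)[C@@H](C)C[C@@]1(C(C)=O)O | intermediate
20 | bis-silyl enol ether (O11–SiMe3, C18(OSiMe3)=C17H2) | C=CC[C@H]1C=C(CO[Si](C)(C)C(C)(C)C)[C@@H](C)C[C@@]1(C(=C)O[Si](C)(C)C)O[Si](C)(C)C | intermediate (not isolated)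
21 | bromomethyl ketone O11-trimethylsilyl ether | C=CC[C@H]1C=C(CO[Si](C)(C)C(C)(C)C)[C@@H](C)C[C@@]1(C(=O)CBr)O[Si](C)(C)C | intermediate
22 | γ-keto aldehyde (C15 aldehyde, (R)-C16, C18 ketone, O11–SiMe3) | C=CC[C@H]1C=C(CO[Si](C)(C)C(C)(C)C)[C@@H](C)C[C@@]1(C(=O)C[C@@H](C=O)[C@H](C)C[C@H](C)C=C)O[Si](C)(C)C | intermediate
23 | lithium alkoxide of the 1-ethoxyvinyl adduct at C15 | C=CC[C@H]1C=C(CO[Si](C)(C)C(C)(C)C)[C@@H](C)C[C@@]1(C(=O)C[C@@H](C(O[Li])C(=C)OCC)[C@H](C)C[C@H](C)C=C)O[Si](C)(C)C | intermediate (not isolated)
24 | dihydroxy diketone (C15–OH, C14 acetyl, C18 ketone, C10–OH) | C=CC[C@H]1C=C(CO[Si](C)(C)C(C)(C)C)[C@@H](C)C[C@@]1(C(=O)C[C@@H](C(O)C(C)=O)[C@H](C)C[C@H](C)C=C)O | intermediate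
25 | C15 tert-butyldimethylsilyl ether of 24 | C=CC[C@H]1C=C(CO[Si](C)(C)C(C)(C)C)[C@@H](C)C[C@@]1(C(=O)C[C@@H](C(O[Si](C)(C)C(C)(C)C)C(C)=O)[C@H](C)C[C@H](C)C=C)O | intermediate
26 | hydroxy enone (cyclohexenone C14=O, C13=C18; C10–OH) | C=CC[C@H]1C=C(CO[Si](C)(C)C(C)(C)C)[C@@H](C)C[C@@]1(C2=CC(=O)C(O[Si](C)(C)C(C)(C)C)[C@H](C2)[C@H](C)C[C@H](C)C=C)O | intermediate
27 | enone methyl carbonate (O11–C12(=O)OMe) | C=CC[C@H]1C=C(CO[Si](C)(C)C(C)(C)C)[C@@H](C)C[C@@]1(C2=CC(=O)C(O[Si](C)(C)C(C)(C)C)[C@H](C2)[C@H](C)C[C@H](C)C=C)OC(=O)OC | intermediate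
28 | copper enolate (C13=C14–O–Cu, C18–H; phosphine ligands omitted) | C=CC[C@H]1C=C(CO[Si](C)(C)C(C)(C)C)[C@@H](C)C[C@@]1([C@H]2C=C(O[Cu])C(O[Si](C)(C)C(C)(C)C)[C@H](C2)[C@H](C)C[C@H](C)C=C)OC(=O)OC | intermediate (not isolated)
29 | β-keto-γ-lactone (C13–H, cis-fused) | C=CC[C@H]1C=C(CO[Si](C)(C)C(C)(C)C)[C@@H](C)C[C@@]12OC(=O)[C@H]3C(=O)C(O[Si](C)(C)C(C)(C)C)[C@H](C[C@@H]23)[C@H](C)C[C@H](C)C=C | intermediate
30 | C13-methylated β-keto-γ-lactone | C=CC[C@H]1C=C(CO[Si](C)(C)C(C)(C)C)[C@@H](C)C[C@@]12OC(=O)[C@@]3(C)C(=O)C(O[Si](C)(C)C(C)(C)C)[C@H](C[C@@H]23)[C@H](C)C[C@H](C)C=C | intermediate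
31 | macrocyclic alkene (C2=C3) | C[C@@H]1C=CC[C@H]2C=C(CO[Si](C)(C)C(C)(C)C)[C@@H](C)C[C@@]23OC(=O)[C@@]2(C)C(=O)C(O[Si](C)(C)C(C)(C)C)[C@H](C[C@H]23)[C@H](C)C1 | intermediate
32 | saturated macrocycle (bis-silyl ether) | C[C@@H]1CCC[C@H]2C=C(CO[Si](C)(C)C(C)(C)C)[C@@H](C)C[C@@]23OC(=O)[C@@]2(C)C(=O)C(O[Si](C)(C)C(C)(C)C)[C@H](C[C@H]23)[C@H](C)C1 | intermediate
33 | diol (C7–CH2OH, C15–OH) | C[C@@H]1CCC[C@H]2C=C(CO)[C@@H](C)C[C@@]23OC(=O)[C@@]2(C)C(=O)C(O)[C@H](C[C@H]23)[C@H](C)C1 | intermediate
34 | hydroxy acid (C7–CO2H, C15–OH) | C[C@@H]1CCC[C@H]2C=C(C(=O)O)[C@@H](C)C[C@@]23OC(=O)[C@@]2(C)C(=O)C(O)[C@H](C[C@H]23)[C@H](C)C1 | intermediate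
35 | CNP0115928.1 | C[C@@H]1CCC[C@H]2C=C(C(=O)O)[C@@H](C)C[C@@]23OC(=O)[C@@]2(C)C(=O)C(=O)[C@H](C[C@H]23)[C@H](C)C1 | target

**Step count and risks**

Total step count: 27. Longest linear sequence: 18 steps (steps 9, 10, 12, then 13 to 27).

Steps most likely to fail:

1. Step 21 (proposed new method). The copper enolate may be protonated or silylated before it attacks the weakly electrophilic carbonate, so that plain conjugate reduction results, or 1,2-reduction may compete at the hindered enone. The fallback sets out from 26 and uses known chemistry. Conjugate reduction of the free hydroxy enone with [(Ph3P)CuH]6 and protonation should give the saturated hydroxy ketone F1 with the same anti delivery of hydrogen to C18. Acylation with ClCO2Me, pyridine and DMAP should give the saturated ketone methyl carbonate F2. NaH in THF (0 °C to rt) then effects a classical Dieckmann-type cyclisation under equilibrating conditions, in which only the C13 enolate reaches C12 through a five-membered transition state (the C15 enolate would need a seven-membered ring). This returns to the route at 29.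

2. Step 23. Ring closure on the rigid spiro-tricyclic core may be slow, so that intermolecular metathesis and oligomer formation take over. The fallback sets out from 27 and closes the macrocycle before the lactone, while C18 is still trigonal and the two alkene arms are more mobile. Ring-closing metathesis with the second-generation Grubbs catalyst at high dilution should give the macrocyclic enone carbonate F3. The conditions of step 21 then give the macrocyclic β-keto lactone F4, in which the 1,3-bridge forces the cis relation of C10 and C19. Methylation with K2CO3 and MeI returns to the route at 31.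

3. Step 16. Radical generation from the hindered bromoketone or its capture by the enamine may be inefficient, and the γ-keto aldehyde may lose configuration at C16 by enolisation under the amine conditions. The fallback sets out from 6 and 21 and replaces the radical coupling by an auxiliary-controlled SN2 alkylation. Condensation of 6 with (S)-1-amino-2-(methoxymethyl)pyrrolidine gives the SAMP hydrazone F5. Deprotonation with LiN(iPr)2 (THF, 0 °C) and alkylation of the azaenolate with 21 at −100 °C should give the alkylated hydrazone F6, with R at C16 by the established facial sense. Cleavage with aqueous oxalic acid and ether returns to the route at 22.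

Further compounds
F1 | step 21 | saturated hydroxy ketone (C18–H, C13H2, C10–OH) | C=CC[C@H]1C=C(CO[Si](C)(C)C(C)(C)C)[C@@H](C)C[C@@]1([C@H]2CC(=O)C(O[Si](C)(C)C(C)(C)C)[C@H](C2)[C@H](C)C[C@H](C)C=C)O
F2 | step 21 | saturated ketone methyl carbonate | C=CC[C@H]1C=C(CO[Si](C)(C)C(C)(C)C)[C@@H](C)C[C@@]1([C@H]2CC(=O)C(O[Si](C)(C)C(C)(C)C)[C@H](C2)[C@H](C)C[C@H](C)C=C)OC(=O)OC
F3 | step 23 | macrocyclic enone methyl carbonate (C2=C3) | C[C@@H]1C=CC[C@H]2C=C(CO[Si](C)(C)C(C)(C)C)[C@@H](C)C[C@]2(OC(=O)OC)C3=CC(=O)C(O[Si](C)(C)C(C)(C)C)[C@H](C3)[C@H](C)C1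
F4 | step 23 | macrocyclic β-keto-γ-lactone (C13–H, C2=C3) | C[C@@H]1C=CC[C@H]2C=C(CO[Si](C)(C)C(C)(C)C)[C@@H](C)C[C@@]23OC(=O)[C@H]2C(=O)C(O[Si](C)(C)C(C)(C)C)[C@H](C[C@H]23)[C@H](C)C1
F5 | step 16 | SAMP hydrazone of 6 | COC[C@@H]1CCCN1/N=C/C[C@H](C)C[C@H](C)C=C
F6 | step 16 | C16-alkylated SAMP hydrazone | C=CC[C@H]1C=C(CO[Si](C)(C)C(C)(C)C)[C@@H](C)C[C@@]1(C(=O)C[C@@H](/C=N/N2CCC[C@H]2COC)[C@H](C)C[C@H](C)C=C)O[Si](C)(C)C
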